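**Retrosynthetic overview**
1. Target 13 is opened at the C4–C5 ring bond to the Z-keto-enal 12. This is the O2-oxidised form of furyl diol 9. The forward step is furan photooxygenation followed by a chelate-controlled 4π (vinylogous aldol) ring contraction that sets C4 and C5 from C6.
2. Diol 9 is cut at the furan–carbinol bond into 2-furyllithium and dioxolanone 5, which serves as a masked (S)-2-hydroxyoctadecanal after DIBAL-H reduction.
3. Dioxolanone 5 is cut at C7–C8. The forward step is an anodic mixed Kolbe coupling of L-malic acid acetonide 3 with palmitic acid 4.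
4. C6 is the L-malic acid stereocentre. The only carbocycle is formed in the last step, and purchased furan supplies C1–C4.

Assumption: the target is taken exactly as drawn, (4S,5S)-4,5-dihydroxy-5-[(1S)-1-hydroxyheptadecyl]cyclopent-2-en-1-one, with a cis-4,5-diol.
Locants used below: ring C1 (C=O), C2=C3, C4 (CHOH), C5 (C–OH); side chain C6 (CHOH), C7–C22.

**Step 1**
Reactants: 1 L-malic acid; 2 2,2-dimethoxypropane
Product: 3 [(4S)-2,2-dimethyl-5-oxo-1,3-dioxolan-4-yl]acetic acid
Conditions: 2 (3 equiv), p-TsOH·H2O (2 mol %), rt, 3 h; crystallise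
Reagents that add atoms: 2,2-dimethoxypropane (2), COC(C)(C)OC
Why: Acid-catalysed transacetalisation closes the α-hydroxy acid unit selectively to the five-membered dioxolanone, leaves the β-carboxyl free and does not touch the stereocentre.

**Step 2**
Reactants: 3 [(4S)-2,2-dimethyl-5-oxo-1,3-dioxolan-4-yl]acetic acid; 4 palmitic acid
Product: 5 (5S)-5-hexadecyl-2,2-dimethyl-1,3-dioxolan-4-one
Conditions: Pt anode/Pt cathode, undivided cell, 4 (5 equiv), Et3N (5 mol % of total acid), MeOH, 40–45 °C, ca. 200 mA cm⁻², 1.3 F per mol acid; chromatography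
Reagents that add atoms: palmitic acid (4), CCCCCCCCCCCCCCCC(=O)O
Why: In this mixed Kolbe electrolysis, anodic decarboxylation gives two primary radicals that couple at platinum; the radical from 3 carries no α-heteroatom, so it is not over-oxidised to a cation, the excess of 4 steers 3 into the cross product, and the stereocentre lies one carbon away from the radical and is untouched.

**Step 3**
Reactants: 5 (5S)-5-hexadecyl-2,2-dimethyl-1,3-dioxolan-4-one; 6 furan
Product: 9 (2S)-1-(furan-2-yl)octadecane-1,2-diol (C1 epimer mixture), via 2-furyllithium 7 (not isolated), via aluminium lactolate 8 (not isolated)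
Conditions: 6 (2.8 equiv), n-BuLi (2.5 equiv), THF, –78 to 0 °C; separately 5, DIBAL-H (1.1 equiv), CH2Cl2, –78 °C, 1 h; cannulate 7 into 8, –78 to 0 °C; H2O, aq. Rochelle salt
Reagents that add atoms: furan (6), c1ccoc1
Why: In this one-pot partial reduction/organolithium addition the lactolate 8 acts as a masked α-hydroxy aldehyde, so C2 does not epimerise at low temperature, and the new C1 carbinol may form as any mixture because this carbon becomes planar in step 4.

**Step 4**
Reactants: 9 (2S)-1-(furan-2-yl)octadecane-1,2-diol (C1 epimer mixture)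
Product: 13 (4S,5S)-4,5-dihydroxy-5-[(1S)-1-hydroxyheptadecyl]cyclopent-2-en-1-one, via furan endoperoxide 10 (not isolated), via pyranone hemiacetal 11 (not isolated), via Z-keto-enal 12 (not isolated)
Conditions: O2 (1 atm), tetraphenylporphyrin (0.5 mol %), white LED, CH2Cl2, –20 °C; lamp off, Ar purge, Me2S (3 equiv), –20 °C to rt; then MgBr2·OEt2 (2 equiv), Et3N (2.2 equiv), –20 to 0 °C; pH 5 citrate buffer
Reagents that add atoms: oxygen, O=O
Why: Proposed new method: a photooxygenative, magnesium-templated Piancatelli-type ring contraction of a 2-furyl-1,2-diol; sensitised singlet oxygen adds [4+2] to the furan (10) and Me2S cleaves the O–O bond to give 12, which rests as its hemiacetal 11 (this part is the known singlet-oxygen Achmatowicz reaction); the new part is that MgBr2/Et3N soft-enolises 12 to the E-enediolate held in a six-membered O6–Mg–O1 chelate (Fráter–Seebach type), and the 4π array C5=C1–C2=C3–C4=O···Mg then closes thermally and conrotatorily (a vinylogous intramolecular aldol) to form C4–C5; both C1 epimers of 9 converge because C5 becomes planar; with the C6 branch and O4 both "outside" on the U-shaped array, conrotation puts them trans, so O4 and O5 end up cis; C4 bonds to the C5 face anti to the C16H33 chain of the chelate, which for (6S) gives (4S,5S); the competing O1/O5 five-ring chelate would place the C6 branch "inside" and should close far more slowly; C5 is quaternary, so the product cannot dehydrate; the closest known reaction types are the base-induced pyranone to 4,5-dihydroxycyclopentenone ring contraction, the Piancatelli rearrangement and the one-pot furan photooxygenation/aldol route to 4-hydroxycyclopentenones, none of which has been run under chelate control from an exocyclic carbinol stereocentre.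

**Compound list**
1 | L-malic acid, (S)-2-hydroxybutanedioic acid | OC(=O)C[C@H](O)C(=O)O | starting material
2 | 2,2-dimethoxypropane | COC(C)(C)OC | starting material
3 | [(4S)-2,2-dimethyl-5-oxo-1,3-dioxolan-4-yl]acetic acid | CC1(C)O[C@@H](CC(=O)O)C(=O)O1 | intermediate
4 | palmitic acid (hexadecanoic acid) | CCCCCCCCCCCCCCCC(=O)O | starting material
5 | (5S)-5-hexadecyl-2,2-dimethyl-1,3-dioxolan-4-one | CC1(C)O[C@@H](CCCCCCCCCCCCCCCC)C(=O)O1 | intermediate
6 | furan | c1ccoc1 | starting material
7 | 2-furyllithium | [Li]c1ccco1 | intermediate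
8 | diisobutyl{[(5S)-5-hexadecyl-2,2-dimethyl-1,3-dioxolan-4-yl]oxy}aluminium (lactol carbon unassigned) | CC1(C)O[C@@H](CCCCCCCCCCCCCCCC)C(O[Al](CC(C)C)CC(C)C)O1 | intermediate
9 | (2S)-1-(furan-2-yl)octadecane-1,2-diol (C1 epimer mixture) | CCCCCCCCCCCCCCCC[C@H](O)C(O)c1ccco1 | intermediate
10 | 1-[(2S)-1,2-dihydroxyoctadecyl]-2,3,7-trioxabicyclo[2.2.1]hept-5-ene (isomer mixture) | CCCCCCCCCCCCCCCC[C@H](O)C(O)C12OOC(O1)C=C2 | intermediate
11 | 6-hydroxy-2-[(1S)-1-hydroxyheptadecyl]-2H-pyran-3(6H)-one (C2/C6 isomer mixture) | CCCCCCCCCCCCCCCC[C@H](O)C1OC(O)C=CC1=O | intermediate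
12 | (2Z,6S)-5,6-dihydroxy-4-oxodocos-2-enal (C5 epimer mixture, reacts as its Mg enediolate chelate) | CCCCCCCCCCCCCCCC[C@H](O)C(O)C(=O)/C=C\C=O | intermediate
13 | (4S,5S)-4,5-dihydroxy-5-[(1S)-1-hydroxyheptadecyl]cyclopent-2-en-1-one | CCCCCCCCCCCCCCCC[C@H](O)[C@@]1(O)C(=O)C=C[C@@H]1O | target

**Total step count:** 4. **Longest linear sequence:** 4 (1 → 3 → 5 → 9 → 13).

**Steps most likely to fail**

*Step 4 (the proposed new step).*
- Risks: the facial selectivity could be low if unchelated or O1/O5-chelated enediolates also cyclise. Retro-aldol loss of heptadecanal from 12 and reversible oxa-Michael addition of O6 are further side paths.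
- Fallback: this uses known chemistry and moves the stereocontrol from the C–C bond formation to a hydroxyl-directed reduction. It sets out from 9 and comes back at 13.
- Diol 9 is oxidised by the classical Achmatowicz reaction (NBS, NaHCO3, THF–H2O, 0 °C) and 11 is isolated.
- Et3N in DMF (rt to 60 °C) brings about the known untemplated ring contraction. It gives 4,5-dihydroxy-5-[(1S)-1-hydroxyheptadecyl]cyclopent-2-en-1-one as a mixture of ring diastereomers F1.
- Without separation, MnO2 in CH2Cl2 oxidises only the allylic C4 carbinol. The product is 2-hydroxy-2-[(1S)-1-hydroxyheptadecyl]cyclopent-4-ene-1,3-dione F2, in which C5 is no longer stereogenic.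
- Evans–Saksena reduction (Me4NBH(OAc)3, MeCN–AcOH, –30 °C) binds boron to O6 and delivers hydride to the ring face that carries C6, so O4 ends up cis to O5.
- In the chair-like transition state, the carbonyl that lets the C16H33 chain sit equatorial is the one reduced. This gives the 4,6-anti diol, which is 13.

*Step 2.*
- Risks: the statistical hydrocarbon and bis-dioxolanone homodimers lower the yield, the waxy hydrocarbon can foul the electrodes, and the dioxolanone may slowly undergo methanolysis.
- Fallback: a thermal nickel-catalysed decarboxylative alkyl–alkyl coupling. It sets out from 3 and comes back at 5.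
- Acid 3 is esterified with N-hydroxyphthalimide (DIC, cat. DMAP, CH2Cl2) to 1,3-dioxoisoindolin-2-yl [(4S)-2,2-dimethyl-5-oxo-1,3-dioxolan-4-yl]acetate F3.
- 1-Bromopentadecane and Mg in THF give pentadecylmagnesium bromide F4. ZnCl2 (0.5 equiv) converts it into dipentadecylzinc F5.
- NiCl2·glyme with 4,4'-di-tert-butyl-2,2'-bipyridine in THF–DMF at rt couples F3 with F5 to give 5.

*Step 3.*
- Risks: the lactolate 8 may release the aldehyde too slowly or unevenly, and liberated acetone competes for 7.
- Fallback: acylation followed by reduction instead of reduction followed by addition. It sets out from 5 and comes back at 9.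
- Reagent 7 (1.1 equiv) is added to 5 in THF at –78 °C. The lithium hemiketal collapses on a mildly acidic quench to (2S)-1-(furan-2-yl)-2-hydroxyoctadecan-1-one F6.
- F6 is isolated and reduced with NaBH4 in MeOH at 0 °C to 9. The epimer ratio is again irrelevant.

**Further compounds**
F1 | step 4 | 4,5-dihydroxy-5-[(1S)-1-hydroxyheptadecyl]cyclopent-2-en-1-one, mixture of ring diastereomers | CCCCCCCCCCCCCCCC[C@H](O)C1(O)C(=O)C=CC1O
F2 | step 4 | 2-hydroxy-2-[(1S)-1-hydroxyheptadecyl]cyclopent-4-ene-1,3-dione | CCCCCCCCCCCCCCCC[C@H](O)C1(O)C(=O)C=CC1=O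
F3 | step 2 | 1,3-dioxoisoindolin-2-yl [(4S)-2,2-dimethyl-5-oxo-1,3-dioxolan-4-yl]acetate | CC1(C)O[C@@H](CC(=O)ON2C(=O)c3ccccc3C2=O)C(=O)O1
F4 | step 2 | pentadecylmagnesium bromide | CCCCCCCCCCCCCCC[Mg]Br
F5 | step 2 | dipentadecylzinc | CCCCCCCCCCCCCCC[Zn]CCCCCCCCCCCCCCC
F6 | step 3 | (2S)-1-(furan-2-yl)-2-hydroxyoctadecan-1-one | CCCCCCCCCCCCCCCC[C@H](O)C(=O)c1ccco1
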